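The constants used here were drawn at random within sensible limits; what happens was integrated by code.

The ratio of the rate at which D captures X to the rate at which X decays to Z is followed here through the flasks below.

    D + X → D.X, rate k1*[D]*[X]^0.5 (k1 = 0.029 L⁰·⁵ mol⁻⁰·⁵ s⁻¹, Ea1 = 71.0 kJ mol⁻¹)
    D.X → Q (k2 = 4.3 × 10⁻⁶ s⁻¹, Ea2 = 111 kJ mol⁻¹)
    X → Z (k3 = 0.0069 s⁻¹, Ea3 = 82.0 kJ mol⁻¹)
    (constants at 25 °C)

| flask | D | X | temperature | time | remark |
|---|---|---|---|---|---|
| eta | 0.22 M | 0.220 M (fed, over 15 min) | 25 °C | 40 min | all else is in the flask from the start; the feed brings no volume worth counting |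
| theta | 0.22 M (fed, over 15 min) | 0.220 M | 25 °C | 40 min | all else is in the flask from the start; the feed brings no volume worth counting |
| epsilon | 0.22 M (fed, over 15 min) | 0.220 M |  | 40 min | the addition at −5 °C, then warmed to 25 °C; the feed brings no volume worth counting |
| beta | 0.22 M | 0.220 M |  | 40 min | everything together at the start at −5 °C, warmed to 25 °C at 15 min |
| gamma | 0.22 M (fed, over 1.5 min) | 0.220 M | 25 °C | 40 min | all else is in the flask from the start; the feed brings no volume worth counting |

- at 25 °C the constants are as listed, elsewhere as the activation energies make them

- the flask with the highest amount of D.X, in percent of the D charged ("all alike" if they lie within 1.5 percentage points) (eta / theta / epsilon / beta / gamma / all alike)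
- final D.X, as a percentage of the D charged, in eta
- final D.X, as a percentage of the D charged, in theta
- final D.X, as a percentage of the D charged, in epsilon
- final D.X, as a percentage of the D charged, in beta
- final D.X, as a percentage of the D charged, in gamma

Let k_c be the capture constant, 0.029 L⁰·⁵ mol⁻⁰·⁵ s⁻¹, and k_d the decay constant of X, 0.0069 s⁻¹. Then the ratio, a selectivity factor, is r = k_c[D]/(k_d√[X]), and it rises as [X] falls.

What [X] does the feed hold in eta? X arrives at f = 0.0147 M min⁻¹, and its lifetime, 2.42 min, is shorter than the feed. So [X] stays quasi-steady, and if capture takes up the feed, √[X] = f/(k_c[D]). This gives r = ([D]/D_c)², where the crossover concentration D_c = √(k_d f)/k_c = 0.0448 M is the [D] at which capture and decay of the fed X run equally. At the start of eta, r = 24.1.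

How much X does decay take as D is consumed? Integrating k_d[X] with d[D] = −f dt gives, in closed form, the loss L = D_c²(1/D_end − 1/D_start). The charges in eta are equal, so D_end equals L. The resulting quadratic gives L = 0.0405 M, and D.X comes to 81.6%. The step to Q takes about 1.03% of D.X in the time, which is neglected.

Can another recipe beat this? In theta, counting as captured the D delivered within one lifetime of X gives 16.1%. With everything present, r starts at 1.97 at 25 °C and at 3.24 at −5 °C, so the starting shares of capture are 66.3% and 76.4%. Taking the first for gamma and the second for beta and epsilon, the highest score goes to eta.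

The forecast also chose eta, with 87% (83% to 90%) for eta, higher than this reckoning, and 20%, 65%, 70% and 54% for theta, epsilon, beta and gamma, reasoning that "Feeding X into excess D (eta) keeps X low, which favours the half-order capture over the first-order loss".

The simulation gives eta as the best flask, with D.X at 84.5% in eta, 20.4% in theta, 65.3% in epsilon, 70.4% in beta and 53.5% in gamma. In eta at 7.04 min, X went to D.X 9.1 times as fast as to Z, and the Z standing at 40.0 min, 0.0325 M, lies below L. A neighbour of eta charged with 0.55 M of D ends with [D] far above D_c; the same integral gives L = 0.00243 M, and that neighbour holds 0.00235 M of Z at 40.0 min.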